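## Retrosynthetic overview
1. Target ⇐ global desilylation ⇐ axial 4-OH, set by L-Selectride reduction of a 2,6-cis, 2,3-trans tetrahydropyran-4-one.
2. The pyranone ring forms by an acid-mediated oxocarbenium/enol cyclisation (Maitland–Japp/Prins type) of a β-hydroxy ketone with 4-silyloxybenzaldehyde. This sets C2 and C3, and C6 is carried in.
3. The β-hydroxy ketone comes from a reagent-controlled boron aldol of a methyl ketone with 3-arylpropanal, which sets C6.
4. The methyl ketone comes from Rh-catalysed asymmetric 1,4-addition of an (E)-styrylboronic acid to an enone, which sets the side-chain CH (Ca).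
5. The enone comes from cross-metathesis of a Brown-derived (S)-homoallylic silyl ether with methyl vinyl ketone. That Brown allylation sets the side-chain carbinol (Cb).

Assumptions:
- All phenols are carried as TIPS ethers and the side-chain carbinol as a TBDPS ether. This avoids hydrogenolysis, which would reduce the styrene, and all five silyl groups leave with fluoride at the end.
- The enantiomer of each chiral reagent or ligand (Ipc-boranes, Rh-diene) is chosen to give the configuration in the target SMILES.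

## Route

**Step 1**
Reactants: 1 (4-hydroxybenzaldehyde)
Product: 2 (4-TIPSO-benzaldehyde)
Conditions: TIPSCl, imidazole, DMF, rt
Reagents that add atoms: TIPSCl, CC(C)[Si](Cl)(C(C)C)C(C)C
Why: Silylation of the phenol gives a base-, acid- and fluoride-cleavable protecting group compatible with everything downstream.

**Step 2**
Reactants: 2
Product: 3 (4-TIPSO-phenylacetylene)
Conditions: Ohira–Bestmann reagent, K2CO3, MeOH, rt
Reagents that add atoms: dimethyl (1-diazo-2-oxopropyl)phosphonate, COP(=O)(OC)C(=[N+]=[N-])C(C)=O (supplies the alkyne carbon)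
Why: The Seyferth–Gilbert homologation (Ohira–Bestmann variant) converts ArCHO to the terminal alkyne without touching the aryl TIPS ether.

**Step 3**
Reactants: 3
Product: 4 ((E)-2-(4-TIPSO-phenyl)vinylboronic acid)
Conditions: catecholborane, THF, 70 °C; then H2O
Reagents that add atoms: catecholborane, B1Oc2ccccc2O1; water, O
Why: Syn hydroboration of the terminal alkyne gives the (E)-alkenylborane, and hydrolysis gives the boronic acid that feeds the Hayashi–Miyaura addition in step 9.

**Step 4**
Reactants: 5 (methyl 3-(4-hydroxyphenyl)propanoate)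
Product: 6 (methyl 3-(4-TIPSO-phenyl)propanoate)
Conditions: TIPSCl, imidazole, DMF, rt
Reagents that add atoms: TIPSCl, CC(C)[Si](Cl)(C(C)C)C(C)C
Why: Chemoselective silylation of the phenol.

**Step 5**
Reactants: 6
Product: 7 (3-(4-TIPSO-phenyl)propanal)
Conditions: DIBAL-H (1.05 equiv), CH2Cl2, −78 °C
Reagents that add atoms: none (hydride only)
Why: A single hydride delivery to the ester gives a stable tetrahedral aluminium hemiacetal at −78 °C, so the reaction stops at the aldehyde (partial ester reduction).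

**Step 6**
Reactants: 7
Product: 8 ((S)-1-(4-TIPSO-phenyl)hex-5-en-3-ol)
Conditions: (+)-Ipc2B(allyl), Et2O, −78 °C; then NaOH, H2O2
Reagents that add atoms: (+)-B-allyldiisopinocampheylborane, C=CCB(C1C(C)C2CC1C2(C)C)C1C(C)C2CC1C2(C)C
Why: Brown asymmetric allylboration goes through a closed Zimmerman–Traxler transition state, and the Ipc ligands direct allyl delivery to the Re face. This sets the Cb carbinol as (S), and the aryl silyl ether is untouched.

**Step 7**
Reactants: 8
Product: 9 (TBDPS ether of 8)
Conditions: TBDPSCl, imidazole, DMF, rt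
Reagents that add atoms: TBDPSCl, CC(C)(C)[Si](Cl)(c1ccccc1)c1ccccc1
Why: The secondary alcohol is protected with an acid-stable group so that it survives the TFA cyclisation in step 11 and cannot form a hemiketal with the C4 ketone.

**Step 8**
Reactants: 9; 10 (methyl vinyl ketone)
Product: 11 ((3E,6S)-6-TBDPSO-8-(4-TIPSO-phenyl)oct-3-en-2-one)
Conditions: Hoveyda–Grubbs II (5 mol %), CH2Cl2, 40 °C
Reagents that add atoms: none (MVK is a numbered reactant; ethylene is lost)
Why: Olefin cross-metathesis between a type-I terminal alkene and an electron-poor vinyl ketone gives the (E)-enone, and the stereocentre is not involved.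

**Step 9**
Reactants: 11; 4
Product: 12 ((4R,6S)-4-[(E)-styryl]-6-TBDPSO-8-aryl-octan-2-one)
Conditions: [Rh(cod)Cl]2 / chiral diene (2.5 / 5.5 mol %), KOH (aq), dioxane/H2O, 50 °C
Reagents that add atoms: none (the styryl group comes from 4; catalyst only)
Why: Hayashi–Miyaura Rh-catalysed asymmetric 1,4-addition of the alkenylboronic acid to the (E)-enone. The chiral diene controls the enone face and sets Ca (S in the target, R by CIP in this intermediate), and catalyst control should dominate the remote Cb centre. The E-styrene is retained. The new Ca–Cb pair is 1,3-syn as required.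

**Step 10**
Reactants: 12; 7
Product: 13 ((3S,7R,9S)-β-hydroxy ketone)
Conditions: (−)-Ipc2BCl, i-Pr2NEt, CH2Cl2, 0 °C → −78 °C; add 7, −78 → −25 °C; then MeOH, pH 7 buffer, H2O2
Reagents that add atoms: none (boron is removed in the oxidative work-up)
Why: Paterson boron aldol. Ipc2BCl/amine enolises the methyl ketone at the less hindered CH3, and the chiral boron enolate adds to the aldehyde face that gives the (S)-C6 carbinol. The aldehyde carbon becomes C6 and the methyl carbon becomes C5.

**Step 11**
Reactants: 13; 2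
Product: 14 ((2S,3R,6S)-2,6-cis, 2,3-trans THP-4-one)
Conditions: TFA (10 equiv), CH2Cl2, 0 °C → rt, 12 h
Reagents that add atoms: none (TFA is a promoter only; water is lost)
Why: C6–OH and ArCHO form an oxocarbenium ion, which is attacked intramolecularly by the C3 enol (Maitland–Japp/Prins-type cyclisation, forming C2–C3 and C2–O1). The chair transition state with aryl and arylethyl equatorial gives 2,6-cis. The α-stereocentre C3 equilibrates under acid to the equatorial, 2,3-trans isomer. Enolisation toward C5 is geometrically non-productive.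

**Step 12**
Reactants: 14
Product: 15 (fully silylated target, 4-axial alcohol)
Conditions: L-Selectride, THF, −78 °C; then NaBO3, H2O
Reagents that add atoms: none (hydride only)
Why: The bulky hydride attacks the all-equatorial ketone along the equatorial trajectory and delivers H equatorially, giving the axial 4-OH (4S), cis to the equatorial 3-substituent. The silyl ethers and the styrene are inert.

**Step 13**
Reactants: 15
Product: 16 (Blepharocalyxin C)
Conditions: TBAF, AcOH (buffer), THF, 40 °C
Reagents that add atoms: none (all five Si groups are removed)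
Why: Fluoride cleaves the four aryl-OTIPS groups and the alkyl OTBDPS group without touching the styrene, the benzylic pyran ether or any stereocentre.

## Compound list
1 | 4-hydroxybenzaldehyde | O=Cc1ccc(O)cc1 | starting material
2 | 4-(triisopropylsilyloxy)benzaldehyde | O=Cc1ccc(O[Si](C(C)C)(C(C)C)C(C)C)cc1 | intermediate
3 | 1-ethynyl-4-(TIPSO)benzene | C#Cc1ccc(O[Si](C(C)C)(C(C)C)C(C)C)cc1 | intermediate
4 | (E)-2-[4-(TIPSO)phenyl]vinylboronic acid | OB(O)/C=C/c1ccc(O[Si](C(C)C)(C(C)C)C(C)C)cc1 | intermediate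
5 | methyl 3-(4-hydroxyphenyl)propanoate | COC(=O)CCc1ccc(O)cc1 | starting material
6 | methyl 3-[4-(TIPSO)phenyl]propanoate | COC(=O)CCc1ccc(O[Si](C(C)C)(C(C)C)C(C)C)cc1 | intermediate
7 | 3-[4-(TIPSO)phenyl]propanal | O=CCCc1ccc(O[Si](C(C)C)(C(C)C)C(C)C)cc1 | intermediate
8 | (S)-1-[4-(TIPSO)phenyl]hex-5-en-3-ol | C=CC[C@@H](O)CCc1ccc(O[Si](C(C)C)(C(C)C)C(C)C)cc1 | intermediate
9 | (S)-TBDPS ether of 8 | C=CC[C@@H](O[Si](c1ccccc1)(c1ccccc1)C(C)(C)C)CCc1ccc(O[Si](C(C)C)(C(C)C)C(C)C)cc1 | intermediate
10 | methyl vinyl ketone (but-3-en-2-one) | C=CC(C)=O | starting material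
11 | (3E,6S)-6-TBDPSO-8-[4-(TIPSO)phenyl]oct-3-en-2-one | CC(=O)/C=C/C[C@@H](O[Si](c1ccccc1)(c1ccccc1)C(C)(C)C)CCc1ccc(O[Si](C(C)C)(C(C)C)C(C)C)cc1 | intermediate
12 | (4R,6S)-4-{(E)-2-[4-(TIPSO)phenyl]ethenyl}-6-TBDPSO-8-[4-(TIPSO)phenyl]octan-2-one | O([Si](C(C)C)(C(C)C)C(C)C)c1ccc(/C=C/[C@H](C[C@@H](O[Si](c2ccccc2)(c2ccccc2)C(C)(C)C)CCc2ccc(O[Si](C(C)C)(C(C)C)C(C)C)cc2)CC(C)=O)cc1 | intermediate
13 | (3S,7R,9S)-9-TBDPSO-3-hydroxy-7-[(E)-aryl-ethenyl]-1,11-bis[4-(TIPSO)phenyl]undecan-5-one | O([Si](C(C)C)(C(C)C)C(C)C)c1ccc(/C=C/[C@H](C[C@@H](O[Si](c2ccccc2)(c2ccccc2)C(C)(C)C)CCc2ccc(O[Si](C(C)C)(C(C)C)C(C)C)cc2)CC(=O)C[C@@H](O)CCc2ccc(O[Si](C(C)C)(C(C)C)C(C)C)cc2)cc1 | intermediate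
14 | (2S,3R,6S)-2,6-cis-2-aryl-6-(2-arylethyl)-3-[side chain]-tetrahydropyran-4-one, all equatorial (aryl = 4-TIPSO-phenyl) | O([Si](C(C)C)(C(C)C)C(C)C)c1ccc(/C=C/[C@H](C[C@@H](O[Si](c2ccccc2)(c2ccccc2)C(C)(C)C)CCc2ccc(O[Si](C(C)C)(C(C)C)C(C)C)cc2)[C@@H]2[C@@H](c3ccc(O[Si](C(C)C)(C(C)C)C(C)C)cc3)O[C@@H](CCc3ccc(O[Si](C(C)C)(C(C)C)C(C)C)cc3)CC2=O)cc1 | intermediate
15 | (2S,3S,4S,6S)-4-axial alcohol, penta-silylated target | O([Si](C(C)C)(C(C)C)C(C)C)c1ccc(/C=C/[C@H](C[C@@H](O[Si](c2ccccc2)(c2ccccc2)C(C)(C)C)CCc2ccc(O[Si](C(C)C)(C(C)C)C(C)C)cc2)[C@@H]2[C@@H](c3ccc(O[Si](C(C)C)(C(C)C)C(C)C)cc3)O[C@@H](CCc3ccc(O[Si](C(C)C)(C(C)C)C(C)C)cc3)C[C@@H]2O)cc1 | intermediate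
16 | Blepharocalyxin C | Oc1ccc(/C=C/[C@H](C[C@@H](O)CCc2ccc(O)cc2)[C@@H]2[C@@H](c3ccc(O)cc3)O[C@@H](CCc3ccc(O)cc3)C[C@@H]2O)cc1 | target

**Total steps:** 13
**Longest linear sequence:** 10 (steps 4 → 13, via 5 → 6 → 7 → 8 → 9 → 11 → 12 → 13 → 14 → 15 → 16)

## Three steps most likely to fail
1. **Step 9 (Rh-catalysed addition; 1,4-selectivity, ee, and Ca configuration on an acyclic enone).**
   Fallback: build Ca by desymmetrising 3-styrylglutaric anhydride (cinchona-catalysed alcoholysis). Then elaborate the two arms: one by Weinreb amide → MeMgBr to the methyl ketone, the other to the Cb carbinol via the (S)-epoxide.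
2. **Step 10 (Paterson aldol; enantio- and diastereoselectivity of a methyl ketone with a linear aldehyde).**
   Fallback: open (S)-2-(4-TIPSO-phenethyl)oxirane (from Jacobsen hydrolytic kinetic resolution) with the lithiated N,N-dimethylhydrazone of 12 at the methyl carbon, then cleave the hydrazone (CuCl2 or NaIO4) to give 13.
3. **Step 11 (TFA cyclisation; C5 β-elimination of the C6–OH, or acid sensitivity of the p-silyloxystyrene).**
   Fallback: use potassium vinyltrifluoroborate in step 9 instead of 4. Do the cyclisation on the vinyl substrate, then install the styrene by cross-metathesis with 4-TIPSO-styrene after step 12 and desilylate in step 13.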